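The oxolane ring is cut across two C–C bonds, C2–C3 and C4–C5. This leaves the three-atom unit C5–O1–C2(aryl) and the two-carbon unit C3–C4. Both bonds are made in one Prins–pinacol rearrangement of a 2-aryl-4-[(Z)-alkenyl]-1,3-dioxolane. The alkene becomes C3–C4 and the acetal supplies C5–O1–C2. The dioxolane carbinol carbon, a temporary tether atom between C5 and C4, is extruded as a formyl group on C4. The step exploits the all-cis array at C2, C3 and C4: Z geometry, a chair transition state and allylic strain at the single L-glyceraldehyde-derived stereocentre set all three centres. Baeyer–Villiger oxidation then turns C4–CHO into C4–OH with retention.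

Key step: step 5

Assumption: (S)-glyceraldehyde acetonide 1 is taken as a catalogue compound and distilled before use. Oxolane numbering is O1, C2 (aryl), C3 (CH2O-ester), C4 (OH), C5 (CH2). Acetal 9 is a mixture of epimers at the acetal carbon and is drawn without configuration there. The descriptor changes from 1 to 3 (S to R) and at C3 from 12 and 13 to 14 (S to R) come from CIP priorities only, not from any inversion.

Step 1
Reactants: 1 (S)-2,2-dimethyl-1,3-dioxolane-4-carbaldehyde; 2 methyl (triphenylphosphoranylidene)acetate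
Product: 3 methyl (Z)-3-[(4R)-2,2-dimethyl-1,3-dioxolan-4-yl]prop-2-enoate
Conditions: MeOH, 0 °C; the E isomer is removed by chromatography
Reagents that add atoms: methyl (triphenylphosphoranylidene)acetate, COC(=O)C=P(c1ccccc1)(c1ccccc1)c1ccccc1
Why: Wittig olefination, in which a stabilised ylide adds to an alpha-alkoxy aldehyde in methanol under kinetic control to favour the Z enoate, while the dioxolane stereocentre is not touched.

Step 2
Reactants: 3 methyl (Z)-3-[(4R)-2,2-dimethyl-1,3-dioxolan-4-yl]prop-2-enoate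
Product: 4 (Z)-3-[(4R)-2,2-dimethyl-1,3-dioxolan-4-yl]prop-2-en-1-ol
Conditions: i-Bu2AlH (2.3 equiv), CH2Cl2, −78 °C; aq. potassium sodium tartrate
Reagents that add atoms: none
Why: 1,2-reduction of an enoate with i-Bu2AlH should give the allylic alcohol with the Z geometry and the acetonide intact.

Step 3
Reactants: 4 (Z)-3-[(4R)-2,2-dimethyl-1,3-dioxolan-4-yl]prop-2-en-1-ol; 5 3,4-dimethoxybenzoyl chloride
Product: 6 (Z)-3-[(4R)-2,2-dimethyl-1,3-dioxolan-4-yl]prop-2-en-1-yl 3,4-dimethoxybenzoate
Conditions: Et3N, cat. DMAP, CH2Cl2, 0 °C to rt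
Reagents that add atoms: 3,4-dimethoxybenzoyl chloride, COc1ccc(C(=O)Cl)cc1OC
Why: DMAP-catalysed acylation of a primary alcohol installs the ester of the target early, so that no protecting group is needed on this oxygen.

Step 4
Reactants: 6 (Z)-3-[(4R)-2,2-dimethyl-1,3-dioxolan-4-yl]prop-2-en-1-yl 3,4-dimethoxybenzoate; 7 3,4-dimethoxybenzaldehyde (veratraldehyde)
Product: 9 (Z)-3-[(4R)-2-(3,4-dimethoxyphenyl)-1,3-dioxolan-4-yl]prop-2-en-1-yl 3,4-dimethoxybenzoate (both epimers at the acetal carbon), via diol 8 (not isolated)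
Conditions: AcOH/H2O 4:1, 40 °C, evaporation with toluene; then 7, cat. PPTS, toluene, reflux, Dean–Stark trap
Reagents that add atoms: 3,4-dimethoxybenzaldehyde, COc1ccc(C=O)cc1OC
Why: Acetal exchange (acetonide hydrolysis, then azeotropic acetalisation of the 1,2-diol) leaves the carbinol stereocentre untouched, and the configuration of the new acetal carbon is irrelevant because step 5 planarises it.

Step 5
Reactants: 9 (Z)-3-[(4R)-2-(3,4-dimethoxyphenyl)-1,3-dioxolan-4-yl]prop-2-en-1-yl 3,4-dimethoxybenzoate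
Product: 12 [(2S,3S,4S)-2-(3,4-dimethoxyphenyl)-4-formyloxolan-3-yl]methyl 3,4-dimethoxybenzoate (all-cis), via oxocarbenium ion 10 (not isolated), via oxan-4-yl cation 11 (not isolated)
Conditions: SnCl4 (2 equiv), CH2Cl2, −78 to −20 °C; cold aq. NaHCO3; the crude aldehyde is used at once
Reagents that add atoms: none
Why: SnCl4 opens either acetal epimer of 9 at the allylic oxygen to the (E)-oxocarbenium ion 10, whose alkene carbon bearing the CH2O-ester attacks the oxocarbenium carbon (C3–C2 bond) to give the oxan-4-yl cation 11, and the OCH2 carbon then shifts from the stannylated carbinol carbon to the cationic carbon (C5–C4 bond) while that carbinol carbon becomes the formyl group. This is the known Prins–pinacol rearrangement of 4-alkenyl-1,3-dioxolanes to 3-acyl- and 3-formyloxolanes, and a 2-oxonia-Cope/aldol sequence, if it intervenes, makes the same two bonds and the same product. The oxolane is closed indirectly: a 6-endo-trig Prins closure builds an oxane ring that the 1,2-shift contracts to the five-membered ring, while the dioxolane is opened. In the chair the aryl group of the E-oxocarbenium ion is equatorial (C2), the Z alkene forces the CH2O arm axial and hence cis to the aryl group (C3), and C5, held by O1 on the alkene face already attacked by C2, can only add suprafacially, so that the Z geometry becomes the cis C3/C4 relation (C4). The absolute sense comes from the (R)-carbinol carbon: A(1,3) strain with the Z substituent selects the chair in which its H, not its O–Sn bond, faces the CH2O arm, so that this stereocentre is read out into C2, C3 and C4 before it is destroyed. The step needs opening at the allylic and not at the primary acetal oxygen (the other mode offers only a 5-endo path and reverts) and migration of the ring carbon rather than of the equally aligned carbinol hydrogen, which the oxygen substituent on the migrating carbon should favour; the low temperature guards C4 (alpha to CHO) and benzylic C2 against epimerisation.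

Step 6
Reactants: 12 [(2S,3S,4S)-2-(3,4-dimethoxyphenyl)-4-formyloxolan-3-yl]methyl 3,4-dimethoxybenzoate
Product: 14 [(2S,3R,4S)-2-(3,4-dimethoxyphenyl)-4-hydroxyoxolan-3-yl]methyl 3,4-dimethoxybenzoate (all-cis), via formate 13 (not isolated)
Conditions: mCPBA, CH2Cl2, 0 °C to rt; aqueous wash; then cat. K2CO3, MeOH, 0 °C
Reagents that add atoms: mCPBA, O=C(OO)c1cccc(Cl)c1
Why: Baeyer–Villiger oxidation of an alpha-branched aldehyde should move the secondary ring carbon C4 to oxygen with retention of configuration, and the resulting formate is methanolysed far faster than the electron-rich primary aryl ester.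

Compound list
1 | (S)-2,2-dimethyl-1,3-dioxolane-4-carbaldehyde | O=C[C@@H]1COC(C)(C)O1 | starting material
2 | methyl (triphenylphosphoranylidene)acetate | COC(=O)C=P(c1ccccc1)(c1ccccc1)c1ccccc1 | starting material
3 | methyl (Z)-3-[(4R)-2,2-dimethyl-1,3-dioxolan-4-yl]prop-2-enoate | COC(=O)/C=C\[C@@H]1COC(C)(C)O1 | intermediate
4 | (Z)-3-[(4R)-2,2-dimethyl-1,3-dioxolan-4-yl]prop-2-en-1-ol | OC/C=C\[C@@H]1COC(C)(C)O1 | intermediate
5 | 3,4-dimethoxybenzoyl chloride | COc1ccc(C(=O)Cl)cc1OC | starting material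
6 | (Z)-3-[(4R)-2,2-dimethyl-1,3-dioxolan-4-yl]prop-2-en-1-yl 3,4-dimethoxybenzoate | COc1ccc(cc1OC)C(=O)OC/C=C\[C@@H]1COC(C)(C)O1 | intermediate
7 | 3,4-dimethoxybenzaldehyde | COc1ccc(C=O)cc1OC | starting material
8 | (2Z,4R)-4,5-dihydroxypent-2-en-1-yl 3,4-dimethoxybenzoate | COc1ccc(cc1OC)C(=O)OC/C=C\[C@@H](O)CO | intermediate
9 | (Z)-3-[(4R)-2-(3,4-dimethoxyphenyl)-1,3-dioxolan-4-yl]prop-2-en-1-yl 3,4-dimethoxybenzoate, both epimers at the acetal carbon | COc1ccc(cc1OC)C(=O)OC/C=C\[C@@H]1COC(O1)c1ccc(OC)c(OC)c1 | intermediate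
10 | (E)-3,4-dimethoxybenzylidene oxocarbenium ion on the primary oxygen, with the (R)-carbinol oxygen bound as tetrachlorostannate alkoxide (zwitterion) | COc1ccc(cc1OC)C(=O)OC/C=C\[C@@H](O[Sn-](Cl)(Cl)(Cl)Cl)C/[O+]=C/c1ccc(OC)c(OC)c1 | intermediate
11 | 2-aryl-3-(aroyloxymethyl)-5-(tetrachlorostannyloxy)oxan-4-yl cation (aryl equatorial, CH2O arm axial, O–Sn equatorial; zwitterion) | COc1ccc(cc1OC)C(=O)OC[C@@H]1[CH+][C@@H](O[Sn-](Cl)(Cl)(Cl)Cl)CO[C@@H]1c1ccc(OC)c(OC)c1 | intermediate
12 | [(2S,3S,4S)-2-(3,4-dimethoxyphenyl)-4-formyloxolan-3-yl]methyl 3,4-dimethoxybenzoate, all-cis | COc1ccc(C(=O)OC[C@@H]2[C@H](C=O)CO[C@@H]2c2ccc(OC)c(OC)c2)cc1OC | intermediate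
13 | [(2S,3S,4S)-2-(3,4-dimethoxyphenyl)-4-(formyloxy)oxolan-3-yl]methyl 3,4-dimethoxybenzoate, all-cis | COc1ccc(C(=O)OC[C@@H]2[C@H](OC=O)CO[C@@H]2c2ccc(OC)c(OC)c2)cc1OC | intermediate
14 | [(2S,3R,4S)-2-(3,4-dimethoxyphenyl)-4-hydroxyoxolan-3-yl]methyl 3,4-dimethoxybenzoate, all-cis | COc1ccc(C(=O)OC[C@@H]2[C@H](O)CO[C@@H]2c2ccc(OC)c(OC)c2)cc1OC | target

Total step count: 6. Longest linear sequence: 6 steps (1 to 14).

Steps most likely to fail

Step 5. Several processes may compete with the rearrangement.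
- The Prins closure may be slow, because the alkene is flanked by two allylic C–O bonds and the oxocarbenium ion is strongly stabilised by the dimethoxyphenyl group.
- The ester carbonyl may capture the cation, or the allylic ester may ionise under SnCl4.
- The carbinol hydrogen may shift instead of the ring carbon.
- The minor chair may erode the facial selectivity.
- C2 or C4 may epimerise.

The fallback keeps the ester out of the key step and acylates last. It sets out from 4 and comes back at 14.
- TBDPSCl and imidazole give the silyl ether of 4 F1.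
- AcOH/H2O gives the silyloxy diol F2, and veratraldehyde 7 with cat. PPTS gives the silyloxy aryl acetal F3.
- SnCl4 rearranges the more electron-rich, non-participating alkene to the silyloxymethyl formyloxolane F4.
- mCPBA gives the silyloxymethyl formate F5, and cat. K2CO3 in MeOH gives the silyloxymethyl oxolanol F6.
- Bu4NF gives the oxolane diol F7.
- Acylation with 5 (2,4,6-collidine, CH2Cl2, −20 °C) takes place at the primary hydroxyl, away from the crowded secondary one, and gives 14.

Step 6. Hydrogen may migrate instead of C4 in the peracid adduct, which would lead to over-oxidation at the formyl carbon. The alpha-carbon of the crowded all-cis aldehyde may also epimerise before it is oxidised.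

The fallback sets out from 12 and comes back at 14.
- The weakly basic MeTi(OiPr)3 adds to the aldehyde only and gives the 1-hydroxyethyl oxolane F8, whose carbinol epimers do not matter.
- Dess–Martin periodinane gives the methyl ketone F9.
- In F9 only C4 competes with methyl, so mCPBA with NaHCO3 in CH2Cl2 should give the C4 acetate F10 with retention.
- Cat. K2CO3 in MeOH then gives 14.

Step 1. Control of the alkene geometry may be poor, and the labile alpha-alkoxy aldehyde may oligomerise or partly racemise.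

The fallback sets the geometry by syn hydrogenation. It sets out from 1 and comes back at 4.
- The Ohira–Bestmann reagent with K2CO3 in MeOH gives the ethynyl dioxolane F11.
- n-BuLi, then paraformaldehyde, gives the propargylic alcohol F12.
- H2 over Pd/CaCO3 poisoned with Pb(OAc)2, with quinoline, gives 4.

Further compounds
F1 | step 5 | tert-butyl{[(Z)-3-[(4R)-2,2-dimethyl-1,3-dioxolan-4-yl]prop-2-en-1-yl]oxy}diphenylsilane | CC(C)(C)[Si](c1ccccc1)(c1ccccc1)OC/C=C\[C@@H]1COC(C)(C)O1
F2 | step 5 | (2R,3Z)-5-[(tert-butyldiphenylsilyl)oxy]pent-3-ene-1,2-diol | CC(C)(C)[Si](c1ccccc1)(c1ccccc1)OC/C=C\[C@@H](O)CO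
F3 | step 5 | tert-butyl{[(Z)-3-[(4R)-2-(3,4-dimethoxyphenyl)-1,3-dioxolan-4-yl]prop-2-en-1-yl]oxy}diphenylsilane, both epimers at the acetal carbon | CC(C)(C)[Si](c1ccccc1)(c1ccccc1)OC/C=C\[C@@H]1COC(O1)c1ccc(OC)c(OC)c1
F4 | step 5 | (3S,4S,5S)-4-{[(tert-butyldiphenylsilyl)oxy]methyl}-5-(3,4-dimethoxyphenyl)oxolane-3-carbaldehyde, all-cis | CC(C)(C)[Si](c1ccccc1)(c1ccccc1)OC[C@@H]1[C@H](C=O)CO[C@@H]1c1ccc(OC)c(OC)c1
F5 | step 5 | (3S,4S,5S)-4-{[(tert-butyldiphenylsilyl)oxy]methyl}-5-(3,4-dimethoxyphenyl)oxolan-3-yl formate, all-cis | CC(C)(C)[Si](c1ccccc1)(c1ccccc1)OC[C@@H]1[C@H](OC=O)CO[C@@H]1c1ccc(OC)c(OC)c1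
F6 | step 5 | (3S,4R,5S)-4-{[(tert-butyldiphenylsilyl)oxy]methyl}-5-(3,4-dimethoxyphenyl)oxolan-3-ol, all-cis | CC(C)(C)[Si](c1ccccc1)(c1ccccc1)OC[C@@H]1[C@H](O)CO[C@@H]1c1ccc(OC)c(OC)c1
F7 | step 5 | (3S,4R,5S)-5-(3,4-dimethoxyphenyl)-4-(hydroxymethyl)oxolan-3-ol, all-cis | OC[C@@H]1[C@H](O)CO[C@@H]1c1ccc(OC)c(OC)c1
F8 | step 6 | [(2S,3S,4S)-2-(3,4-dimethoxyphenyl)-4-(1-hydroxyethyl)oxolan-3-yl]methyl 3,4-dimethoxybenzoate, both carbinol epimers | COc1ccc(C(=O)OC[C@@H]2[C@H](C(C)O)CO[C@@H]2c2ccc(OC)c(OC)c2)cc1OC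
F9 | step 6 | [(2S,3S,4S)-4-acetyl-2-(3,4-dimethoxyphenyl)oxolan-3-yl]methyl 3,4-dimethoxybenzoate, all-cis | COc1ccc(C(=O)OC[C@@H]2[C@H](C(C)=O)CO[C@@H]2c2ccc(OC)c(OC)c2)cc1OC
F10 | step 6 | [(2S,3S,4S)-4-(acetyloxy)-2-(3,4-dimethoxyphenyl)oxolan-3-yl]methyl 3,4-dimethoxybenzoate, all-cis | COc1ccc(C(=O)OC[C@@H]2[C@H](OC(C)=O)CO[C@@H]2c2ccc(OC)c(OC)c2)cc1OC
F11 | step 1 | (4R)-4-ethynyl-2,2-dimethyl-1,3-dioxolane | C#C[C@@H]1COC(C)(C)O1
F12 | step 1 | 3-[(4R)-2,2-dimethyl-1,3-dioxolan-4-yl]prop-2-yn-1-ol | OCC#C[C@@H]1COC(C)(C)O1
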